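**Retrosynthetic overview**

1. The allylic acetate and the (Z)-enal are unveiled last. The side chain is completed by ligand-controlled addition of an (E)-alkenylzinc, made from (S)-citronellal, to an (E)-enal obtained by SeO2 oxidation of a prenyl terminus.
2. The only ring, the cyclohexane, is closed in one operation from an acyclic keto alkynoate and methyl acrylate. Nickel-catalysed alkylative coupling joins the acrylate β-carbon to the alkyne and the resulting zinc enolate closes onto the methyl ketone. The same step brings in the vinylic methyl, fixes the geometry of the tetrasubstituted exocyclic alkene and sets the tertiary carbinol. The acrylate carboxyl is then removed (Barton).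
3. Enabling feature: in the precursor the ketone carbonyl carbon and the alkyne carbon β to the ester are 1,4-related, separated only by the quaternary C(CH3) carbon and the CH carbon that carries the silyloxypropyl chain. The two acrylate carbons therefore complete a six-membered carbocycle, and the ester-bearing exocyclic alkene biases the chair of the ring closure.
4. The keto alkynoate comes from geraniol. An enantioselective Ireland–Claisen rearrangement sets the vicinal quaternary/tertiary pair, the vinyl group becomes the methyl ketone (Wacker) and the carboxyl becomes the alkynoate (Corey–Fuchs).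
5. Chiral-pool mapping: the ten geraniol carbons supply the quaternary ring carbon and its methyl, the carbinol carbon and its methyl, and six side-chain carbons. (S)-Citronellal supplies the remote methyl stereocentre.

Key step: step 9

Assumption: the senses of induction of the chiral controller in step 3 ((S,S)-bromoborane giving the (2S,3R) acid) and of the ligand in step 14 ((+)-MIB giving the (R)-carbinol) follow the accepted transition-state models; the enantiomeric reagent is used should either prove opposite.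

**Route**

Step 1
Reactants: 1 δ-valerolactone
Product: 3 5-[(tert-butyldiphenylsilyl)oxy]pentanoic acid, via sodium 5-hydroxypentanoate 2 (not isolated)
Conditions: NaOH, MeOH–H2O, rt; evaporate; TBDPSCl (2.2 equiv), imidazole, DMF, rt; K2CO3, MeOH–THF–H2O; acidify to pH 4
Reagents that add atoms: sodium hydroxide, [Na+].[OH-]; tert-butyl(chloro)diphenylsilane, CC(C)(C)[Si](Cl)(c1ccccc1)c1ccccc1
Why: Lactone saponification, silylation and mild cleavage of the labile silyl ester should give the ω-silyloxy acid (silyl ether protection).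

Step 2
Reactants: 3 silyloxy acid; 4 geraniol
Product: 5 geranyl 5-[(tert-butyldiphenylsilyl)oxy]pentanoate
Conditions: EDC·HCl, DMAP (cat.), CH2Cl2, 0 °C → rt
Reagents that add atoms: none
Why: Steglich-type carbodiimide esterification of a primary allylic alcohol, no stereocentre being formed.

Step 3
Reactants: 5 geranyl ester
Product: 7 (2S,3R)-2-[3-(tert-butyldiphenylsilyloxy)propyl]-3,7-dimethyl-3-vinyloct-6-enoic acid, via boron ketene acetal 6 (not isolated)
Conditions: (4S,5S)-2-bromo-4,5-diphenyl-1,3-bis(p-tolylsulfonyl)-1,3,2-diazaborolidine (preformed), i-Pr2NEt, CH2Cl2, −78 °C, then −20 °C → 4 °C; aqueous work-up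
Reagents that add atoms: none
Why: Enantioselective Ireland–Claisen rearrangement through a chiral boron ketene acetal, in which the Z(O)-enolate and the (E)-allyl unit should pass a chair transition state with the enolate side chain and the homoprenyl group both equatorial (syn relation of the new quaternary and tertiary centres), while the C2-symmetric sulfonamide ligand on boron selects the enantiotopic face.

Step 4
Reactants: 7 Claisen acid
Product: 8 (2S,3R)-2-[3-(tert-butyldiphenylsilyloxy)propyl]-3,7-dimethyl-3-vinyloct-6-en-1-ol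
Conditions: LiAlH4, THF, 0 °C → reflux; Fieser work-up
Reagents that add atoms: none
Why: Hydride reduction of the acid to the primary alcohol, which should leave the alkenes and the silyl ether untouched.

Step 5
Reactants: 8 primary alcohol
Product: 9 (2S,3R)-2-[3-(tert-butyldiphenylsilyloxy)propyl]-3,7-dimethyl-3-vinyloct-6-enal
Conditions: Dess–Martin periodinane, NaHCO3, CH2Cl2, 0 °C → rt
Reagents that add atoms: none
Why: Buffered Dess–Martin oxidation should give the α-branched aldehyde without epimerisation.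

Step 6
Reactants: 9 aldehyde
Product: 10 1,1-dibromo-3-[3-(tert-butyldiphenylsilyloxy)propyl]-4,8-dimethyl-4-vinylnona-1,7-diene (stereocentres as in 9)
Conditions: CBr4, PPh3, CH2Cl2, 0 °C
Reagents that add atoms: carbon tetrabromide, BrC(Br)(Br)Br
Why: Ramirez dibromo-olefination, the first stage of the Corey–Fuchs sequence.

Step 7
Reactants: 10 dibromoalkene
Product: 12 tert-butyl 4-[3-(tert-butyldiphenylsilyloxy)propyl]-5,9-dimethyl-5-vinyldec-8-en-2-ynoate (stereocentres as in 9), via lithium acetylide 11 (not isolated)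
Conditions: n-BuLi (2.2 equiv), THF, −78 °C; Boc2O, −78 → 0 °C; aq. NH4Cl
Reagents that add atoms: di-tert-butyl dicarbonate, CC(C)(C)OC(=O)OC(=O)OC(C)(C)C
Why: Fritsch–Buttenberg–Wiechell rearrangement to the lithium acetylide (second stage of Corey–Fuchs) and C-acylation with Boc2O should give the alkynoate.

Step 8
Reactants: 12 vinyl alkynoate
Product: 13 tert-butyl (4R,5S)-5-acetyl-4-[3-(tert-butyldiphenylsilyloxy)propyl]-5,9-dimethyldec-8-en-2-ynoate
Conditions: PdCl2 (10 mol %), CuCl (30 mol %), O2 (1 atm), DMF–H2O, rt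
Reagents that add atoms: water, O
Why: Tsuji–Wacker oxidation by Markovnikov oxypalladation of the monosubstituted vinyl group, which should react far faster than the trisubstituted alkene or the electron-poor alkyne.

Step 9
Reactants: 13 keto alkynoate; 14 methyl acrylate
Product: 16 tert-butyl (2Z)-2-{(2R,3S,4S)-2-[3-(tert-butyldiphenylsilyloxy)propyl]-4-hydroxy-5-(methoxycarbonyl)-3,4-dimethyl-3-(4-methylpent-3-en-1-yl)cyclohexylidene}propanoate (epimers at C-5), via methylzinc enolate 15 (not isolated)
Conditions: Ni(cod)2 (10 mol %), Me2Zn (2.5 equiv), methyl acrylate (slow addition), THF, 0 °C → rt; aq. NH4Cl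
Reagents that add atoms: dimethylzinc, C[Zn]C
Why: Proposed new method: zerovalent nickel should join the alkynoate and methyl acrylate by oxidative cyclisation (C–C bond between the alkyne carbon β to the ester and the acrylate β-carbon), Me2Zn then transfers methyl to nickel and reductive elimination puts it on the α-carbon syn to the new bond, releasing methylzinc enolate 15, which adds to the methyl ketone. The closest known reaction type is the nickel-catalysed alkylative three-component coupling of alkynes, enones and organozincs with aldol trapping of its metal enolate; new here is ring closure onto a tethered ketone after an intermolecular coupling of an alkynoate. The cyclohexane closes in a 6-(enolexo)-exo-trig aldol addition. The tertiary carbinol centre is controlled by the chair transition state: allylic 1,3-strain with the ester on the exocyclic alkene holds the silyloxypropyl chain axial, so the ketone should react with its oxygen axial (bridged to zinc) and its methyl equatorial, which puts OH cis to the ring methyl and to that chain, while the ester-bearing centre needs no control because the carboxyl is removed in step 11. The step needs bond formation at the alkyne carbon remote from the ester and syn addition across the alkyne; the polarisation of the alkynoate and the metallacycle secure both, and they fix the tetrasubstituted alkene (methyl cis to the new CH2, ester cis to the stereogenic CH).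

Step 10
Reactants: 16 hydroxy diester
Product: 17 hydroxy acid (the 5-carboxylic acid of 16; tert-butyl ester retained)
Conditions: LiOH·H2O, THF–MeOH–H2O, 0 °C → rt; acidify to pH 4
Reagents that add atoms: lithium hydroxide, [Li+].[OH-]
Why: Saponification of the saturated methyl ester, the tert-butyl ester of the tetrasubstituted enoate being inert to hydroxide.

Step 11
Reactants: 17 hydroxy acid
Product: 19 tert-butyl (2Z)-2-{(2R,3S,4S)-2-[3-(tert-butyldiphenylsilyloxy)propyl]-4-hydroxy-3,4-dimethyl-3-(4-methylpent-3-en-1-yl)cyclohexylidene}propanoate, via thiohydroxamate ester 18 (not isolated)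
Conditions: N-hydroxypyridine-2-thione, DCC, DMAP (cat.), CH2Cl2, dark, rt; t-BuSH, hν (tungsten lamp), 20 °C
Reagents that add atoms: none
Why: Barton reductive decarboxylation, in which the secondary alkyl radical should be reduced by t-BuSH faster than it can cyclise onto the remote alkene, removing the activating carboxyl group of the acrylate.

Step 12
Reactants: 19 hydroxy enoate
Product: 21 side-chain (E)-enal, the 3-[(3E)-4-methyl-5-oxopent-3-en-1-yl] analogue of 19, via allylic alcohol 20 (not isolated)
Conditions: SeO2 (cat.), t-BuOOH, salicylic acid (cat.), CH2Cl2, rt; filter; MnO2, CH2Cl2, rt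
Reagents that add atoms: tert-butyl hydroperoxide, CC(C)(C)OO (the oxygen passes through catalytic selenium dioxide, O=[Se]=O)
Why: Selenium dioxide allylic oxidation (ene reaction then [2,3]-sigmatropic shift) should be selective for the (E)-methyl group of the electron-rich trisubstituted alkene, and MnO2 takes the allylic alcohol to the (E)-enal.

Step 13
Reactants: 22 (S)-citronellal
Product: 24 (S)-3,7-dimethyloct-6-en-1-yne, via alkenyl nonaflate 23 (not isolated)
Conditions: n-C4F9SO2F, phosphazene base P2-Et, DMF, 0 °C → rt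
Reagents that add atoms: none
Why: One-pot conversion of an enolisable aldehyde into the terminal alkyne of the same carbon count by enol nonaflate formation and base-induced elimination, the stereocentre being β to the carbonyl and untouched.

Step 14
Reactants: 21 side-chain enal; 24 alkyne
Product: 27 tert-butyl (2Z)-2-{(2R,3S,4S)-2-[3-(tert-butyldiphenylsilyloxy)propyl]-4-hydroxy-3-[(3E,5R,6E,8S)-5-hydroxy-4,8,12-trimethyltrideca-3,6,11-trien-1-yl]-3,4-dimethylcyclohexylidene}propanoate, via alkenylborane 25 (not isolated), via alkenylzinc 26 (not isolated)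
Conditions: Cy2BH (preformed), toluene, 0 °C → rt; Me2Zn, −78 °C; (+)-MIB (10 mol %); 21, −20 → 0 °C; aq. NH4Cl
Reagents that add atoms: none
Why: Alkyne hydroboration, boron-to-zinc transmetalation and amino-alcohol-catalysed addition of the (E)-alkenylzinc to the enal (catalytic asymmetric vinylation), in which the ligand should control the aldehyde face and set the (R)-carbinol.

Step 15
Reactants: 27 bis-allylic alcohol
Product: 28 triol, the 1-hydroxypropan-2-ylidene analogue of 27 (CO2t-Bu reduced to CH2OH)
Conditions: i-Bu2AlH (excess), CH2Cl2, −78 → 0 °C; Rochelle salt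
Reagents that add atoms: none
Why: 1,2-Reduction of the conjugated tert-butyl ester to the allylic alcohol, with the alkene geometry retained.

Step 16
Reactants: 28 triol
Product: 29 ring enal, (2Z)-2-{...cyclohexylidene}propanal with the free (5R)-carbinol
Conditions: TEMPO (10 mol %), PhI(OAc)2, CH2Cl2, rt
Reagents that add atoms: none
Why: Oxoammonium oxidation should be selective for the primary allylic alcohol over the secondary and tertiary alcohols.

Step 17
Reactants: 29 ring enal
Product: 30 silyl-protected target (the (5R)-acetate of 29)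
Conditions: Ac2O, pyridine, DMAP (cat.), CH2Cl2, 0 °C
Reagents that add atoms: acetic anhydride, CC(=O)OC(C)=O
Why: DMAP-catalysed acetylation of the secondary alcohol, the tertiary alcohol being too hindered to react.

Step 18
Reactants: 30 silyl-protected target
Product: 31 target CNP0259235.1
Conditions: TBAF, AcOH, THF, 0 °C → rt
Reagents that add atoms: none
Why: Fluoride cleavage of the silyl ether, buffered with acetic acid so that the allylic acetate and the enal should survive.

**Compound list**

1 | δ-valerolactone | O=C1CCCCO1 | starting material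
2 | sodium 5-hydroxypentanoate | [Na+].[O-]C(=O)CCCCO | intermediate (not isolated)
3 | 5-[(tert-butyldiphenylsilyl)oxy]pentanoic acid | OC(=O)CCCCO[Si](c1ccccc1)(c1ccccc1)C(C)(C)C | intermediate
4 | geraniol | CC(C)=CCC/C(C)=C/CO | starting material
5 | geranyl 5-[(tert-butyldiphenylsilyl)oxy]pentanoate | CC(C)=CCC/C(C)=C/COC(=O)CCCCO[Si](c1ccccc1)(c1ccccc1)C(C)(C)C | intermediate
6 | Z(O)-boron ketene acetal of 5 (boron in the (4S,5S)-4,5-diphenyl-1,3-ditosyl-1,3,2-diazaborolidine ring) | CC(C)=CCC/C(C)=C/CO/C(=C/CCCO[Si](c1ccccc1)(c1ccccc1)C(C)(C)C)OB1N(S(=O)(=O)c2ccc(C)cc2)[C@@H](c2ccccc2)[C@H](c2ccccc2)N1S(=O)(=O)c1ccc(C)cc1 | intermediate (not isolated)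
7 | (2S,3R)-2-[3-(tert-butyldiphenylsilyloxy)propyl]-3,7-dimethyl-3-vinyloct-6-enoic acid | CC(C)=CCC[C@@](C=C)(C)[C@H](CCCO[Si](c1ccccc1)(c1ccccc1)C(C)(C)C)C(=O)O | intermediate
8 | (2S,3R)-2-[3-(tert-butyldiphenylsilyloxy)propyl]-3,7-dimethyl-3-vinyloct-6-en-1-ol | CC(C)=CCC[C@@](C=C)(C)[C@H](CCCO[Si](c1ccccc1)(c1ccccc1)C(C)(C)C)CO | intermediate
9 | (2S,3R)-2-[3-(tert-butyldiphenylsilyloxy)propyl]-3,7-dimethyl-3-vinyloct-6-enal | CC(C)=CCC[C@@](C=C)(C)[C@H](CCCO[Si](c1ccccc1)(c1ccccc1)C(C)(C)C)C=O | intermediate
10 | 1,1-dibromo-3-[3-(tert-butyldiphenylsilyloxy)propyl]-4,8-dimethyl-4-vinylnona-1,7-diene (stereocentres as in 9) | CC(C)=CCC[C@@](C=C)(C)[C@H](CCCO[Si](c1ccccc1)(c1ccccc1)C(C)(C)C)C=C(Br)Br | intermediate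
11 | lithium acetylide from 10 | CC(C)=CCC[C@@](C=C)(C)[C@H](CCCO[Si](c1ccccc1)(c1ccccc1)C(C)(C)C)C#C[Li] | intermediate (not isolated)
12 | tert-butyl 4-[3-(tert-butyldiphenylsilyloxy)propyl]-5,9-dimethyl-5-vinyldec-8-en-2-ynoate (stereocentres as in 9) | CC(C)=CCC[C@@](C=C)(C)[C@H](CCCO[Si](c1ccccc1)(c1ccccc1)C(C)(C)C)C#CC(=O)OC(C)(C)C | intermediate
13 | tert-butyl (4R,5S)-5-acetyl-4-[3-(tert-butyldiphenylsilyloxy)propyl]-5,9-dimethyldec-8-en-2-ynoate | CC(C)=CCC[C@@](C(C)=O)(C)[C@H](CCCO[Si](c1ccccc1)(c1ccccc1)C(C)(C)C)C#CC(=O)OC(C)(C)C | intermediate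
14 | methyl acrylate | C=CC(=O)OC | starting material
15 | methylzinc ester enolate of the alkyne/acrylate/methyl adduct (alkene: methyl cis to the new CH2) | CC(C)=CCC[C@@](C(C)=O)(C)[C@H](CCCO[Si](c1ccccc1)(c1ccccc1)C(C)(C)C)/C(=C(/C)C(=O)OC(C)(C)C)CC=C(OC)O[Zn]C | intermediate (not isolated)
16 | tert-butyl (2Z)-2-{(2R,3S,4S)-2-[3-(tert-butyldiphenylsilyloxy)propyl]-4-hydroxy-5-(methoxycarbonyl)-3,4-dimethyl-3-(4-methylpent-3-en-1-yl)cyclohexylidene}propanoate (C-5 undefined) | CC(C)=CCC[C@@]1(C)[C@H](CCCO[Si](c2ccccc2)(c2ccccc2)C(C)(C)C)/C(=C(/C)C(=O)OC(C)(C)C)CC(C(=O)OC)[C@]1(C)O | intermediate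
17 | 5-carboxylic acid corresponding to 16 | CC(C)=CCC[C@@]1(C)[C@H](CCCO[Si](c2ccccc2)(c2ccccc2)C(C)(C)C)/C(=C(/C)C(=O)OC(C)(C)C)CC(C(=O)O)[C@]1(C)O | intermediate
18 | 2-thioxopyridin-1(2H)-yl ester of 17 | CC(C)=CCC[C@@]1(C)[C@H](CCCO[Si](c2ccccc2)(c2ccccc2)C(C)(C)C)/C(=C(/C)C(=O)OC(C)(C)C)CC(C(=O)On2ccccc2=S)[C@]1(C)O | intermediate (not isolated)
19 | tert-butyl (2Z)-2-{(2R,3S,4S)-2-[3-(tert-butyldiphenylsilyloxy)propyl]-4-hydroxy-3,4-dimethyl-3-(4-methylpent-3-en-1-yl)cyclohexylidene}propanoate | CC(C)=CCC[C@@]1(C)[C@H](CCCO[Si](c2ccccc2)(c2ccccc2)C(C)(C)C)/C(=C(/C)C(=O)OC(C)(C)C)CC[C@]1(C)O | intermediate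
20 | 3-[(3E)-5-hydroxy-4-methylpent-3-en-1-yl] analogue of 19 | OC/C(C)=C/CC[C@@]1(C)[C@H](CCCO[Si](c2ccccc2)(c2ccccc2)C(C)(C)C)/C(=C(/C)C(=O)OC(C)(C)C)CC[C@]1(C)O | intermediate (not isolated)
21 | 3-[(3E)-4-methyl-5-oxopent-3-en-1-yl] analogue of 19 | O=C/C(C)=C/CC[C@@]1(C)[C@H](CCCO[Si](c2ccccc2)(c2ccccc2)C(C)(C)C)/C(=C(/C)C(=O)OC(C)(C)C)CC[C@]1(C)O | intermediate
22 | (S)-citronellal | O=CC[C@@H](C)CCC=C(C)C | starting material
23 | (3S)-3,7-dimethylocta-1,6-dien-1-yl nonafluorobutanesulfonate (E/Z) | FC(F)(F)C(F)(F)C(F)(F)C(F)(F)S(=O)(=O)OC=C[C@@H](C)CCC=C(C)C | intermediate (not isolated)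
24 | (S)-3,7-dimethyloct-6-en-1-yne | C#C[C@@H](C)CCC=C(C)C | intermediate
25 | dicyclohexyl[(1E,3S)-3,7-dimethylocta-1,6-dien-1-yl]borane | C1CCCCC1B(C1CCCCC1)/C=C/[C@@H](C)CCC=C(C)C | intermediate (not isolated)
26 | methyl[(1E,3S)-3,7-dimethylocta-1,6-dien-1-yl]zinc | C[Zn]/C=C/[C@@H](C)CCC=C(C)C | intermediate (not isolated)
27 | tert-butyl (2Z)-2-{(2R,3S,4S)-2-[3-(tert-butyldiphenylsilyloxy)propyl]-4-hydroxy-3-[(3E,5R,6E,8S)-5-hydroxy-4,8,12-trimethyltrideca-3,6,11-trien-1-yl]-3,4-dimethylcyclohexylidene}propanoate | O[C@H](/C=C/[C@@H](C)CCC=C(C)C)/C(C)=C/CC[C@@]1(C)[C@H](CCCO[Si](c2ccccc2)(c2ccccc2)C(C)(C)C)/C(=C(/C)C(=O)OC(C)(C)C)CC[C@]1(C)O | intermediate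
28 | (2Z)-2-{...cyclohexylidene}propan-1-ol corresponding to 27 (triol) | O[C@H](/C=C/[C@@H](C)CCC=C(C)C)/C(C)=C/CC[C@@]1(C)[C@H](CCCO[Si](c2ccccc2)(c2ccccc2)C(C)(C)C)/C(=C(/C)CO)CC[C@]1(C)O | intermediate
29 | (2Z)-2-{...cyclohexylidene}propanal corresponding to 28 | O[C@H](/C=C/[C@@H](C)CCC=C(C)C)/C(C)=C/CC[C@@]1(C)[C@H](CCCO[Si](c2ccccc2)(c2ccccc2)C(C)(C)C)/C(=C(/C)C=O)CC[C@]1(C)O | intermediate
30 | (5R)-acetate of 29 (tert-butyldiphenylsilyl ether of the target) | CC(=O)O[C@H](/C=C/[C@@H](C)CCC=C(C)C)/C(C)=C/CC[C@@]1(C)[C@H](CCCO[Si](c2ccccc2)(c2ccccc2)C(C)(C)C)/C(=C(/C)C=O)CC[C@]1(C)O | intermediate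
31 | (2Z)-2-{(2R,3S,4S)-3-[(3E,5R,6E,8S)-5-acetoxy-4,8,12-trimethyltrideca-3,6,11-trien-1-yl]-4-hydroxy-2-(3-hydroxypropyl)-3,4-dimethylcyclohexylidene}propanal | CC(=O)O[C@H](/C=C/[C@@H](C)CCC=C(C)C)/C(C)=C/CC[C@@]1(C)[C@H](CCCO)/C(=C(/C)C=O)CC[C@]1(C)O | target

**Step count and risks**

Total steps: 18. Longest linear sequence: 17 (steps 1–12 and 14–18; step 13 makes the side-chain alkyne).

Steps most likely to fail:

1. Step 9 (proposed new method). What may go wrong: nickel-catalysed methyl conjugate addition or alkyne/acrylate co-oligomerisation competing with the three-component coupling, bond formation at the wrong alkyne carbon, incomplete aldol ring closure, or poor facial selectivity at the ketone. The fallback sets out from 13 and comes back at 19, using known reactions only. Syn-carbocupration of the alkynoate with lithium divinylcuprate at −78 °C and trapping of the alkenylcopper with MeI/HMPA should give the tert-butyl 2-methyl-3-vinyl dienoate F1 (methyl cis to vinyl). Hydroboration of its terminal vinyl group with 9-BBN and iodination (I2, NaOMe) should give the primary iodide F2. Samarium diiodide (HMPA, THF) then closes the ring by an intramolecular Barbier addition to the methyl ketone and delivers 19 directly, so steps 10 and 11 are not needed.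

2. Step 14. What may go wrong: erosion of facial selectivity by background addition promoted by the zinc alkoxide of the free tertiary alcohol, and slow addition to the α-branched enal. The fallback sets out from 21 and 24 and comes back at 27. Hydrozirconation of 24 with Cp2Zr(H)Cl and iodinolysis should give the (E)-alkenyl iodide F3. Nozaki–Hiyama–Kishi coupling with 21 (CrCl2, NiCl2 cat., DMSO) should give 27 together with its carbinol epimer F4. MnO2 oxidation of the mixture gives the cross-conjugated dienone F5, and Corey–Bakshi–Shibata reduction ((S)-Me-CBS, catecholborane, the α-methylalkenyl group acting as the large substituent) should return 27.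

3. Step 3. What may go wrong: incomplete control of enolate geometry or of the enantiotopic face, giving the anti diastereomer or low enantiomeric purity. The fallback sets out from 5 and comes back at 8. A classical Ireland–Claisen rearrangement (LDA, THF–DMPU, TBSCl, −78 °C → rt, Z(O) silyl ketene acetal, then hydrolysis) should give the racemic syn acid, that is 7 together with its enantiomer F6. Activation with pivaloyl chloride and acylation of lithiated (S)-4-benzyl-2-oxazolidinone gives the diastereomeric imides F7 (from 7) and F8 (from F6), which are separated by chromatography. Reduction of F7 with LiBH4 gives 8.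

Further compounds
F1 | step 9 | tert-butyl 5-acetyl-4-[3-(tert-butyldiphenylsilyloxy)propyl]-2,5,9-trimethyl-3-vinyldeca-2,8-dienoate (methyl cis to vinyl) | CC(C)=CCC[C@@](C(C)=O)(C)[C@H](CCCO[Si](c1ccccc1)(c1ccccc1)C(C)(C)C)/C(=C(/C)C(=O)OC(C)(C)C)C=C
F2 | step 9 | tert-butyl 5-acetyl-4-[3-(tert-butyldiphenylsilyloxy)propyl]-3-(2-iodoethyl)-2,5,9-trimethyldeca-2,8-dienoate | CC(C)=CCC[C@@](C(C)=O)(C)[C@H](CCCO[Si](c1ccccc1)(c1ccccc1)C(C)(C)C)/C(=C(/C)C(=O)OC(C)(C)C)CCI
F3 | step 14 | (1E,3S)-1-iodo-3,7-dimethylocta-1,6-diene | I/C=C/[C@@H](C)CCC=C(C)C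
F4 | step 14 | (5S)-carbinol epimer of 27 | O[C@@H](/C=C/[C@@H](C)CCC=C(C)C)/C(C)=C/CC[C@@]1(C)[C@H](CCCO[Si](c2ccccc2)(c2ccccc2)C(C)(C)C)/C(=C(/C)C(=O)OC(C)(C)C)CC[C@]1(C)O
F5 | step 14 | dienone from oxidation of 27 and F4 | O=C(/C=C/[C@@H](C)CCC=C(C)C)/C(C)=C/CC[C@@]1(C)[C@H](CCCO[Si](c2ccccc2)(c2ccccc2)C(C)(C)C)/C(=C(/C)C(=O)OC(C)(C)C)CC[C@]1(C)O
F6 | step 3 | (2R,3S)-enantiomer of 7 | CC(C)=CCC[C@](C=C)(C)[C@@H](CCCO[Si](c1ccccc1)(c1ccccc1)C(C)(C)C)C(=O)O
F7 | step 3 | N-acyl (S)-4-benzyl-2-oxazolidinone of 7 | CC(C)=CCC[C@@](C=C)(C)[C@H](CCCO[Si](c1ccccc1)(c1ccccc1)C(C)(C)C)C(=O)N1[C@@H](Cc2ccccc2)COC1=O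
F8 | step 3 | N-acyl (S)-4-benzyl-2-oxazolidinone of F6 | CC(C)=CCC[C@](C=C)(C)[C@@H](CCCO[Si](c1ccccc1)(c1ccccc1)C(C)(C)C)C(=O)N1[C@@H](Cc2ccccc2)COC1=O
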